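The 14-membered carbocycle is opened at C2–C3, the two-carbon bridge between the acetoxy carbon C1 and the C4 enone carbonyl. C1 and C2 then become the vinyl carbinol of (R)-linalool, whose chain already holds C14, C13, C12 and the isopropylidene group. C4–C11 is geraniol, and C3 comes from a vinyl Grignard reagent. In one flask, ring-closing metathesis of an acyclic tetraene (linalyl acetate vinyl at one end, C4 vinyl carbinol at the other) closes the ring as a C2=C3 allylic alcohol. A ruthenium hydride then isomerises it to the saturated C2H2–C3H2–C4=O array. The step exploits quaternary C1, which leaves only this direction of alkene migration.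

Key step: step 10

Remark: ring atoms of the target are numbered C1 (acetoxy carbon), C2, C3, C4 (enone C=O), C5(CH3)=C6, C7, C8, C9(CH3)–C10 (epoxide), C11 (C=O), C12 (isopropylidene carbon), C13, C14, and all intermediates keep these numbers; commercial (R)-(−)-linalool is assumed to be of high enantiomeric purity, and any residual mismatch with the epoxide fragment should be removable as a diastereomer after step 6.

Step 1
Reactants: 1 (R)-(−)-linalool
Product: 2 (R)-linalyl acetate
Conditions: Ac2O, Et3N, DMAP (cat.), CH2Cl2, rt
Reagents that add atoms: acetic anhydride, CC(=O)OC(C)=O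
Why: DMAP-catalysed acyl transfer esterifies the tertiary allylic alcohol under basic conditions without touching its C–O bond, so the (R) centre that becomes C1 is retained.

Step 2
Reactants: 2 (R)-linalyl acetate
Product: 3 (3R,6RS)-6-chloro-3,7-dimethylocta-1,7-dien-3-yl acetate
Conditions: Ca(OCl)2, CO2 (s), CH2Cl2/H2O, 0 °C
Reagents that add atoms: calcium hypochlorite (source of HOCl), [Ca+2].[O-]Cl.[O-]Cl
Why: In this ene-type allylic chlorination by hypochlorous acid the electron-rich trisubstituted alkene takes up Cl+ at its less substituted carbon (future C12) and loses a methyl proton to give the transposed isopropenyl chloride, while the vinyl group next to the acetoxy-bearing quaternary carbon is too electron-poor to compete; the new C–Cl centre forms unselectively and is erased in steps 6 to 8.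

Step 3
Reactants: 4 geraniol
Product: 5 (2S,3S)-2,3-epoxygeraniol
Conditions: Ti(OiPr)4 (cat.), L-(+)-diethyl tartrate (cat.), t-BuOOH, 4 Å MS, CH2Cl2, −20 °C
Reagents that add atoms: tert-butyl hydroperoxide, CC(C)(C)OO
Why: In the Sharpless asymmetric epoxidation the titanium/L-(+)-tartrate complex binds the allylic alcohol and delivers oxygen to one face of the 2,3-alkene only, which sets both epoxide centres (future C10 and C9) as 2S,3S, carries the E geometry into the trans relation of CH2OH and chain, and leaves the remote alkene untouched.

Step 4
Reactants: 5 (2S,3S)-2,3-epoxygeraniol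
Product: 6 (2S,3S,6E)-2,3-epoxy-3,7-dimethyloct-6-ene-1,8-diol
Conditions: SeO2 (cat.), t-BuOOH, CH2Cl2, 0 °C to rt
Reagents that add atoms: tert-butyl hydroperoxide (oxygen relayed by catalytic SeO2), CC(C)(C)OO
Why: Selenium dioxide allylic oxidation (ene reaction, then [2,3]-sigmatropic shift) hydroxylates the (E)-methyl group of the only remaining alkene, which fixes the E geometry of the future C5=C6 bond, and any enal formed by over-oxidation converges in step 5.

Step 5
Reactants: 6 (2S,3S,6E)-2,3-epoxy-3,7-dimethyloct-6-ene-1,8-diol
Product: 7 (2R,3S,6E)-2,3-epoxy-3,7-dimethyloct-6-enedial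
Conditions: TEMPO (cat.), PhI(OAc)2, CH2Cl2, rt
Reagents that add atoms: none
Why: The oxoammonium (TEMPO/PhI(OAc)2) oxidation takes both primary alcohols to aldehydes under anhydrous, near-neutral conditions that neither open nor epimerise the epoxide (the C2 descriptor changes only because of the priority switch).

Step 6
Reactants: 3 (3R,6RS)-6-chloro-3,7-dimethylocta-1,7-dien-3-yl acetate; 7 (2R,3S,6E)-2,3-epoxy-3,7-dimethyloct-6-enedial
Product: 9 (1R,9S,10S)-C11-hydroxy enal as C11/C12 epimer mixture, via allylindium diiodide 8 (not isolated)
Conditions: 3, In powder, NaI, DMF, rt; then 7 (1.0 equiv), 0 °C; then H2O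
Reagents that add atoms: none
Why: In this indium-mediated Barbier-type allylation the allylindium settles in its primary form and attacks through a six-membered SE2′ transition state with its γ-carbon (C12); one equivalent should select the inductively activated, non-conjugated epoxy aldehyde (C11) over the conjugated α-methyl enal (C4), acetate and epoxide being tolerated, and the new C11 and C12 centres form as mixtures that steps 7 and 8 erase.

Step 7
Reactants: 9 (1R,9S,10S)-C11-hydroxy enal
Product: 10 (1R,9S,10R)-C11 keto enal with C12 isopropenyl group (C12 epimers)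
Conditions: Dess–Martin periodinane, pyridine, CH2Cl2, 0 °C to rt
Reagents that add atoms: none
Why: Dess–Martin oxidation converts the hindered secondary carbinol into the ketone under buffered, mild conditions that leave enal, epoxide, acetate and alkenes alone, and it removes the C11 stereocenter.

Step 8
Reactants: 10 (1R,9S,10R)-C11 keto enal with C12 isopropenyl group
Product: 11 (1R,9S,10R)-C11 keto enal with C12 isopropylidene group
Conditions: DBU (cat.), CH2Cl2, rt
Reagents that add atoms: none
Why: In this base-catalysed conjugation through the dienolate, DBU reversibly removes the doubly activated C12–H and reprotonation at the terminal CH2 moves the alkene into the tetrasubstituted conjugated position under thermodynamic control, which erases C12 as a stereocenter and removes the 1,1-disubstituted alkene that would close a cyclohexene in step 10.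

Step 9
Reactants: 11 (1R,9S,10R)-C11 keto enal with C12 isopropylidene group
Product: 12 (1R,9S,10R)-seco-tetraene with C4 vinyl carbinol (C4 epimers)
Conditions: CH2=CHMgBr (1.1 equiv), THF, −78 °C; then H2O
Reagents that add atoms: vinylmagnesium bromide, C=C[Mg]Br
Why: The 1,2-Grignard addition at low temperature should select the aldehyde over the C11 ketone, which is flanked by the tetrasubstituted alkene and the epoxide, and over the tertiary acetate for steric reasons; the C4 carbinol centre forms unselectively and is erased in step 10.

Step 10
Reactants: 12 (1R,9S,10R)-seco-tetraene with C4 vinyl carbinol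
Product: 14 target cembranoid (1R,5E,9S,10R), via macrocyclic allylic alcohol 13 (not isolated)
Conditions: second-generation Grubbs catalyst (10 mol %), PhMe (1 mM), 60 °C, Ar purge; then N2/H2 (95:5), 80 °C
Reagents that add atoms: none
Why: Ring-closing olefin metathesis ([2+2]/cycloreversion cycle) starts at the unhindered, hydroxyl-activated C4 vinyl carbinol, and the alkylidene engages the only other monosubstituted alkene, the vinyl group on C1, so that C2=C3 forms, ethylene leaves and the 14-membered carbocycle 13 closes by end-to-end union of two terminal vinyl groups at high dilution (no small ring is formed). Traces of hydrogen then turn the spent carbene into a ruthenium hydride, which adds across C2=C3 with the metal on the less hindered C3 and eliminates the C4–H to give the C3=C4 enol, which tautomerises to the C4 ketone now conjugated with C5=C6. The closest known reaction types are macrocyclic RCM and the one-flask metathesis/allylic alcohol redox isomerisation. No stereocenter is created: both C4 epimers and both alkene geometries of 13 converge on 14, while C1, C9 and C10 are spectators. Selectivity in the metathesis is secured because C5=C6 is trisubstituted, C12=C(CH3)2 is tetrasubstituted and acceptor-bound, and the isopropenyl group was removed in step 8. Selectivity in the hydride stage is secured by quaternary C1, which leaves C4 as the only direction of migration, and by the lower substitution of C2=C3 compared with C5=C6.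

Compound list
1 | (R)-(−)-linalool, (3R)-3,7-dimethylocta-1,6-dien-3-ol | O[C@@](C)(C=C)CCC=C(C)C | starting material
2 | (R)-linalyl acetate, (3R)-3,7-dimethylocta-1,6-dien-3-yl acetate | CC(=O)O[C@@](C)(C=C)CCC=C(C)C | intermediate
3 | (3R,6RS)-6-chloro-3,7-dimethylocta-1,7-dien-3-yl acetate | CC(=O)O[C@@](C)(C=C)CCC(Cl)C(C)=C | intermediate
4 | geraniol, (2E)-3,7-dimethylocta-2,6-dien-1-ol | CC(C)=CCC/C(C)=C/CO | starting material
5 | (2S,3S)-2,3-epoxygeraniol | CC(C)=CCC[C@]1(C)O[C@H]1CO | intermediate
6 | (2S,3S,6E)-2,3-epoxy-3,7-dimethyloct-6-ene-1,8-diol | OC/C(C)=C/CC[C@]1(C)O[C@H]1CO | intermediate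
7 | (2R,3S,6E)-2,3-epoxy-3,7-dimethyloct-6-enedial | O=C/C(C)=C/CC[C@]1(C)O[C@H]1C=O | intermediate
8 | [(6R)-6-acetoxy-2,6-dimethylocta-2,7-dien-1-yl]indium diiodide (alkene geometry undefined, not isolated) | CC(=O)O[C@@](C)(C=C)CCC=C(C)C[In](I)I | intermediate
9 | hydroxy enal: C4 (E)-enal, C9/C10 epoxide, C11 carbinol, C12–H bearing isopropenyl, C1 acetoxy vinyl terminus; 1R,9S,10S, C11/C12 epimers | O=C/C(C)=C/CC[C@]1(C)O[C@H]1C(O)C(CC[C@](C)(C=C)OC(C)=O)C(C)=C | intermediate
10 | β,γ-unsaturated keto enal: as 9 with C11 ketone; 1R,9S,10R, C12 epimers | O=C/C(C)=C/CC[C@]1(C)O[C@H]1C(=O)C(CC[C@](C)(C=C)OC(C)=O)C(C)=C | intermediate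
11 | conjugated keto enal: as 10 with C12=C(CH3)2; 1R,9S,10R | O=C/C(C)=C/CC[C@]1(C)O[C@H]1C(=O)C(CC[C@](C)(C=C)OC(C)=O)=C(C)C | intermediate
12 | seco-tetraene: as 11 with C4 as CH(OH)–CH=CH2; 1R,5E,9S,10R, C4 epimers | C=CC(O)/C(C)=C/CC[C@]1(C)O[C@H]1C(=O)C(CC[C@](C)(C=C)OC(C)=O)=C(C)C | intermediate
13 | (1R,2E,5E,9S,10R)-9,10-epoxy-4-hydroxy-1,5,9-trimethyl-11-oxo-12-(propan-2-ylidene)cyclotetradeca-2,5-dien-1-yl acetate (C4 epimers; C2=C3 drawn E, its geometry is of no consequence; not isolated) | CC(=O)O[C@@]1(C)/C=C/C(O)/C(C)=C/CC[C@]2(C)O[C@H]2C(=O)C(=C(C)C)CC1 | intermediate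
14 | (1R,5E,9S,10R)-9,10-epoxy-1,5,9-trimethyl-4,11-dioxo-12-(propan-2-ylidene)cyclotetradec-5-en-1-yl acetate | CC(=O)O[C@@]1(C)CCC(=O)/C(C)=C/CC[C@]2(C)O[C@H]2C(=O)C(=C(C)C)CC1 | target

Total step count: 10. Longest linear sequence: 8 (steps 3 to 10, from geraniol).

Steps most likely to fail

Step 10. Adventitious ruthenium hydride may isomerise the acyclic vinyl carbinol to its ethyl ketone before the slow closure onto the hindered vinyl group at C1. The hydride stage may also hydrogenate instead of isomerise, or add with the metal on C2 and expel the C1 acetate by β-elimination. The fallback sets out from 12 and comes back at 14. It separates the two events and replaces the redox isomerisation by oxidation and hydrogenation. MnO2 oxidises 12 to the cross-conjugated vinyl ketone F1, which cannot isomerise. A phosphine-free Hoveyda–Grubbs catalyst closes the same C2=C3 bond to give the macrocyclic (2E,5E)-dienone F2. Hydrogen over Wilkinson's catalyst then saturates the only disubstituted alkene to give 14.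

Step 6. The two aldehydes may be poorly discriminated, which would lead to attack at C4 or to double allylation, and some coupling may occur through the α-carbon of the allyl metal. The fallback sets out from 5 and comes back at 11. It postpones the allylic oxidation, so that only one aldehyde is present at the coupling. TEMPO/PhI(OAc)2 gives (2R,3S)-2,3-epoxygeranial F3. Allylindium 8 adds to it to give the homoallylic alcohol F4. Dess–Martin oxidation gives the β,γ-unsaturated ketone F5, and DBU gives the isopropylidene ketone F6. Stoichiometric SeO2 in dioxane then takes the (E)-methyl group of the only electron-rich trisubstituted alkene to the aldehyde level, giving 11.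

Step 8. The deconjugated and conjugated ketones may settle at an unfavourable equilibrium because the tetrasubstituted enone is twisted out of conjugation. Long exposure to base may also cause aldol side reactions of the enal. The fallback sets out from 2 (with 7 as partner) and comes back at 11. It carries the tetrasubstituted alkene in as an alkenyl halide, so that no equilibration is needed. One equivalent of bromine at low temperature adds to the trisubstituted alkene of 2 to give the 6,7-dibromide F7. DBU removes hydrogen bromide across C6–C7 to give the alkenyl bromide F8. A Nozaki–Hiyama–Kishi coupling (CrCl2, cat. NiCl2) joins F8 to the epoxy aldehyde terminus of 7 to give the allylic alcohol F9, and Dess–Martin oxidation of F9 gives 11.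

Further compounds
F1 | step 10 | seco vinyl ketone: 12 with C4 ketone; 1R,5E,9S,10R | C=CC(=O)/C(C)=C/CC[C@]1(C)O[C@H]1C(=O)C(CC[C@](C)(C=C)OC(C)=O)=C(C)C
F2 | step 10 | macrocyclic (2E,5E)-dienone: 14 with C2=C3 double bond; 1R,9S,10R | CC(=O)O[C@@]1(C)/C=C/C(=O)/C(C)=C/CC[C@]2(C)O[C@H]2C(=O)C(=C(C)C)CC1
F3 | step 6 | (2R,3S)-2,3-epoxygeranial | CC(C)=CCC[C@]1(C)O[C@H]1C=O
F4 | step 6 | homoallylic alcohol: 9 with intact terminal isopropylidene in place of the enal; C11/C12 epimers | CC(C)=CCC[C@]1(C)O[C@H]1C(O)C(CC[C@](C)(C=C)OC(C)=O)C(C)=C
F5 | step 6 | β,γ-unsaturated ketone from F4; C12 epimers | CC(C)=CCC[C@]1(C)O[C@H]1C(=O)C(CC[C@](C)(C=C)OC(C)=O)C(C)=C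
F6 | step 6 | C12 isopropylidene ketone from F5 | CC(C)=CCC[C@]1(C)O[C@H]1C(=O)C(CC[C@](C)(C=C)OC(C)=O)=C(C)C
F7 | step 8 | (3R,6RS)-6,7-dibromo-3,7-dimethyloct-1-en-3-yl acetate | CC(=O)O[C@@](C)(C=C)CCC(Br)C(C)(C)Br
F8 | step 8 | (3R)-6-bromo-3,7-dimethylocta-1,6-dien-3-yl acetate | CC(=O)O[C@@](C)(C=C)CCC(Br)=C(C)C
F9 | step 8 | allylic alcohol: 11 with C11 carbinol (C11 epimers) | O=C/C(C)=C/CC[C@]1(C)O[C@H]1C(O)C(CC[C@](C)(C=C)OC(C)=O)=C(C)C
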